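The 14-membered carbocycle is opened at C7–C8 (cembrane numbering: C1 carries the isopropenyl group, C2 the secondary acetate, C18 the acetoxymethyl carbon on C4). There the C7 carbinol flanks the C8=C19 exocyclic methylene, an allylic alcohol that maps onto the addition of an alkenylmetal, made from a 2-iodo-1-alkene, to an aldehyde. One ligand-controlled Ni/Cr coupling forms this bond, closes the only ring, sets C7 (R) and gives the target with both acetates already in place. Its precursor is an acyclic C8 iodoalkene/C7 aldehyde carrying the anti C1/C2 pair, assembled by a nickel-free chromium allylation that joins a geranyl-derived C8–C16 allylic bromide to a C2–C7 enal without touching the iodoalkene.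

Key step: step 14

Assumption: the ligand on chromium in steps 10 and 14 (L*) is an oxazoline–sulfonamide, N-[2-(4-isopropyl-4,5-dihydro-1,3-oxazol-2-yl)-6-methoxyphenyl]methanesulfonamide, accessible in both antipodes. The antipode that gives Re-face addition at C2 (step 10) and Si-face addition at C7 (step 14) is taken to be identified in a short screen.

Step 1
Reactants: 1 geranyl bromide [(2E)-1-bromo-3,7-dimethylocta-2,6-diene]; 2 1-(trimethylsilyl)propyne
Product: 4 trimethyl[(5E)-6,10-dimethylundeca-5,9-dien-1-yn-1-yl]silane, via lithiated silylpropyne 3 (not isolated)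
Conditions: 2, n-BuLi, THF, −78 to −20 °C; then 1, −78 °C to rt
Reagents that add atoms: none
Why: The lithiated silylpropyne is a propargyl anion equivalent that should displace the primary allylic bromide by SN2 at the carbon remote from silicon (propargylic alkylation), leaving the E alkene of the geranyl unit (later C11=C12) unchanged.

Step 2
Reactants: 4 trimethyl[(5E)-6,10-dimethylundeca-5,9-dien-1-yn-1-yl]silane
Product: 5 (5E)-6,10-dimethylundeca-5,9-dien-1-yne
Conditions: K2CO3 (cat.), MeOH, rt
Reagents that add atoms: none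
Why: Base-catalysed methanolysis cleaves only the C(sp)–Si bond (protodesilylation of a silylalkyne), the two alkenes being inert.

Step 3
Reactants: 5 (5E)-6,10-dimethylundeca-5,9-dien-1-yne
Product: 7 (5E)-2-iodo-6,10-dimethylundeca-1,5,9-triene, via iodoalkenylborane 6 (not isolated)
Conditions: B-iodo-9-BBN, pentane, −20 to 0 °C; then AcOH, 0 °C
Reagents that add atoms: B-iodo-9-borabicyclo[3.3.1]nonane, IB1C2CCCC1CCC2
Why: Haloboration adds B–I syn across the terminal alkyne only (boron to the terminal carbon C19, iodine to C8) and protonolysis of the C–B bond by AcOH leaves the 2-iodo-1-alkene, a net Markovnikov hydroiodination that trisubstituted alkenes do not undergo.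

Step 4
Reactants: 7 (5E)-2-iodo-6,10-dimethylundeca-1,5,9-triene
Product: 9 (2E,6E)-10-iodo-2,6-dimethylundeca-2,6,10-trien-1-ol, via overoxidised enal 8 (not isolated)
Conditions: SeO2 (0.2 equiv), tBuOOH (3 equiv), salicylic acid (0.1 equiv), CH2Cl2, 0 °C to rt, stopped at partial conversion; then NaBH4, MeOH, 0 °C
Reagents that add atoms: selenium dioxide, O=[Se]=O; tert-butyl hydroperoxide, CC(C)(C)OO
Why: Riley allylic oxidation (ene reaction then [2,3]-shift) should hydroxylate the E methyl of the exposed terminal isopropylidene group in preference to the internal trisubstituted alkene, as in farnesyl-type chains, while the electron-poor iodoalkene does not compete and NaBH4 returns the portion overoxidised to enal 8 to the alcohol.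

Step 5
Reactants: 9 (2E,6E)-10-iodo-2,6-dimethylundeca-2,6,10-trien-1-ol
Product: 10 (2E,6E)-1-bromo-10-iodo-2,6-dimethylundeca-2,6,10-triene
Conditions: CBr4, PPh3, CH2Cl2, −20 to 0 °C; used promptly
Reagents that add atoms: carbon tetrabromide, BrC(Br)(Br)Br
Why: The Appel reaction converts the primary allylic alcohol into the bromide under neutral conditions, and any allylic or E/Z isomer formed would later converge on the same allylchromium.

Step 6
Reactants: 11 but-2-yne-1,4-diol
Product: 12 4-[(tert-butyldimethylsilyl)oxy]but-2-yn-1-ol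
Conditions: NaH (1.0 equiv), THF, 0 °C to rt; then TBSCl (1.0 equiv)
Reagents that add atoms: tert-butyldimethylsilyl chloride, CC(C)(C)[Si](C)(C)Cl
Why: The monosodium alkoxide of the symmetrical diol should be silylated once (monoprotection by stoichiometric alkoxide formation), the unreacted diol being removed with water.

Step 7
Reactants: 12 4-[(tert-butyldimethylsilyl)oxy]but-2-yn-1-ol
Product: 14 (2Z)-4-[(tert-butyldimethylsilyl)oxy]-3-iodobut-2-en-1-ol, via cyclic vinylalanate 13 (not isolated)
Conditions: NaAlH2(OCH2CH2OMe)2, THF, 0 °C to rt; then I2, THF, −78 to 0 °C; aq. potassium sodium tartrate work-up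
Reagents that add atoms: iodine, II
Why: Hydroxyl-directed trans-hydroalumination places aluminium on the alkyne carbon remote from the hydroxyl in a five-membered alanate, and iodinolysis with retention gives the Z iodide, which fixes the later ring-cis relation of C2 and C5 across C3=C4.

Step 8
Reactants: 14 (2Z)-4-[(tert-butyldimethylsilyl)oxy]-3-iodobut-2-en-1-ol; 15 acrolein diethyl acetal (3,3-diethoxyprop-1-ene)
Product: 17 (2E)-3-{[(tert-butyldimethylsilyl)oxy]methyl}-6,6-diethoxyhex-2-en-1-ol, via alkylborane 16 (not isolated)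
Conditions: 15, 9-BBN, THF, 0 °C to rt; then 14, PdCl2(dppf) (5 mol %), AsPh3, aq. K3PO4, DMF, rt
Reagents that add atoms: none
Why: Anti-Markovnikov hydroboration gives the primary alkylborane 16, which should couple with the alkenyl iodide in a B-alkyl Suzuki–Miyaura reaction with retention of alkene geometry (the descriptor changes to E only through the priority rules), the free hydroxyl, silyl ether and acetal tolerating the mild base.

Step 9
Reactants: 17 (2E)-3-{[(tert-butyldimethylsilyl)oxy]methyl}-6,6-diethoxyhex-2-en-1-ol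
Product: 18 (2E)-3-{[(tert-butyldimethylsilyl)oxy]methyl}-6,6-diethoxyhex-2-enal
Conditions: MnO2 (activated, excess), CH2Cl2, rt; used without storage
Reagents that add atoms: none
Why: MnO2 oxidises only the allylic alcohol to the enal under neutral conditions, which should keep the acetal, the silyl ether and the alkene geometry intact.

Step 10
Reactants: 10 (2E,6E)-1-bromo-10-iodo-2,6-dimethylundeca-2,6,10-triene; 18 (2E)-3-{[(tert-butyldimethylsilyl)oxy]methyl}-6,6-diethoxyhex-2-enal
Product: 19 (4E,6S,7R,10E)-4-{[(tert-butyldimethylsilyl)oxy]methyl}-1,1-diethoxy-14-iodo-10-methyl-7-(prop-1-en-2-yl)pentadeca-4,10,14-trien-6-ol (cembrane C1 R, C2 S, anti)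
Conditions: CrCl2 (15 mol %, nickel-free grade), L* (17 mol %), proton sponge (17 mol %), Mn (2 equiv), Cp2ZrCl2 (1.1 equiv), LiCl, MeCN, rt, no nickel salt
Reagents that add atoms: none
Why: Divalent chromium inserts only into the allylic C–Br bond (the C8–I bond needs nickel), the equilibrating allylchromium adds through its gamma carbon C1 to the aldehyde carbon C2 in a closed chair (catalytic asymmetric Nozaki–Hiyama allylation) that should give the anti C1/C2 pair, and the chiral ligand on chromium selects the Re face of C2 to give 1R,2S, while Cp2ZrCl2 and Mn turn the chromium over without acid that would harm the acetal.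

Step 11
Reactants: 19 (4E,6S,7R,10E)-4-{[(tert-butyldimethylsilyl)oxy]methyl}-1,1-diethoxy-14-iodo-10-methyl-7-(prop-1-en-2-yl)pentadeca-4,10,14-trien-6-ol
Product: 20 (4E,6S,7R,10E)-1,1-diethoxy-4-(hydroxymethyl)-14-iodo-10-methyl-7-(prop-1-en-2-yl)pentadeca-4,10,14-trien-6-ol
Conditions: TBAF, THF, 0 °C to rt
Reagents that add atoms: none
Why: Fluoride cleaves the primary silyl ether (desilylation) and should leave the acetal, the iodoalkene and both stereocentres untouched.

Step 12
Reactants: 20 (4E,6S,7R,10E)-1,1-diethoxy-4-(hydroxymethyl)-14-iodo-10-methyl-7-(prop-1-en-2-yl)pentadeca-4,10,14-trien-6-ol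
Product: 21 (4E,6S,7R,10E)-4-(acetoxymethyl)-1,1-diethoxy-14-iodo-10-methyl-7-(prop-1-en-2-yl)pentadeca-4,10,14-trien-6-yl acetate
Conditions: Ac2O, pyridine, DMAP (cat.), CH2Cl2, 0 °C to rt
Reagents that add atoms: acetic anhydride, CC(=O)OC(C)=O
Why: DMAP-catalysed acylation should esterify both the primary C18 and the hindered secondary C2 hydroxyl with retention at C2, installing the two acetates of the target before ring closure.

Step 13
Reactants: 21 (4E,6S,7R,10E)-4-(acetoxymethyl)-1,1-diethoxy-14-iodo-10-methyl-7-(prop-1-en-2-yl)pentadeca-4,10,14-trien-6-yl acetate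
Product: 22 (4E,6S,7R,10E)-6-acetoxy-4-(acetoxymethyl)-14-iodo-10-methyl-7-(prop-1-en-2-yl)pentadeca-4,10,14-trienal
Conditions: PPTS (0.2 equiv), acetone/H2O 10:1, 40 °C
Reagents that add atoms: water, O
Why: Mild acid-catalysed acetal hydrolysis should release the C7 aldehyde from the acyclic diethyl acetal much faster than the allylic acetates ionise or hydrolyse.

Step 14
Reactants: 22 (4E,6S,7R,10E)-6-acetoxy-4-(acetoxymethyl)-14-iodo-10-methyl-7-(prop-1-en-2-yl)pentadeca-4,10,14-trienal
Product: 23 CNP0077636.1, (1R,2S,3E,7R,11E)-2,18-diacetoxycembra-3,8(19),11,15-tetraen-7-ol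
Conditions: CrCl2 (0.3 equiv), L* (0.33 equiv), proton sponge (0.33 equiv), NiCl2(2,9-dimethyl-1,10-phenanthroline) (5 mol %), Mn (4 equiv), Cp2ZrCl2 (2 equiv), LiCl, MeCN, rt, 22 added by syringe pump to about 2 mM
Reagents that add atoms: none
Why: Zerovalent nickel inserts into the C8–I bond, the alkenyl group passes to trivalent chromium, and the alkenylchromium adds to the C7 aldehyde, after which Cp2ZrCl2 frees the chromium alkoxide and Mn regenerates divalent chromium. The closest known reaction type is the Ni/Cr-mediated (Nozaki–Hiyama–Kishi) macrocyclisation of an iodoalkene onto an aldehyde, including its catalytic asymmetric form with oxazoline–sulfonamide ligands. The 14-membered carbocycle closes by C7–C8 bond formation in the exo mode at the carbonyl carbon (14-exo-trig), and the C8=C19 alkene ends up exocyclic. C7 is the only new stereocentre and its R configuration should be imposed by the chiral ligand on chromium (Si-face attack), because C1 and C2 lie too far away to bias or oppose it. The step needs chemoselectivity for the C(sp2)–I bond over the two allylic acetates, which the much faster oxidative addition to the iodoalkene at low nickel loading should secure. It also needs cyclisation over oligomerisation, which slow addition at high dilution and the chain-stiffening E C11=C12 and ring-cis C3=C4 alkenes should secure.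

Compound list
1 | geranyl bromide, (2E)-1-bromo-3,7-dimethylocta-2,6-diene | BrC/C=C(\C)CCC=C(C)C | starting material
2 | 1-(trimethylsilyl)propyne | CC#C[Si](C)(C)C | starting material
3 | 3-(trimethylsilyl)prop-2-yn-1-yllithium | [Li]CC#C[Si](C)(C)C | intermediate
4 | trimethyl[(5E)-6,10-dimethylundeca-5,9-dien-1-yn-1-yl]silane | C[Si](C)(C)C#CCC/C=C(\C)CCC=C(C)C | intermediate
5 | (5E)-6,10-dimethylundeca-5,9-dien-1-yne | C#CCC/C=C(\C)CCC=C(C)C | intermediate
6 | 9-[(1Z,5E)-2-iodo-6,10-dimethylundeca-1,5,9-trien-1-yl]-9-borabicyclo[3.3.1]nonane | I/C(CC/C=C(\C)CCC=C(C)C)=C\B1C2CCCC1CCC2 | intermediate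
7 | (5E)-2-iodo-6,10-dimethylundeca-1,5,9-triene | C=C(I)CC/C=C(\C)CCC=C(C)C | intermediate
8 | (2E,6E)-10-iodo-2,6-dimethylundeca-2,6,10-trienal | C=C(I)CC/C=C(\C)CC/C=C(\C)C=O | intermediate
9 | (2E,6E)-10-iodo-2,6-dimethylundeca-2,6,10-trien-1-ol | C=C(I)CC/C=C(\C)CC/C=C(\C)CO | intermediate
10 | (2E,6E)-1-bromo-10-iodo-2,6-dimethylundeca-2,6,10-triene | C=C(I)CC/C=C(\C)CC/C=C(\C)CBr | intermediate
11 | but-2-yne-1,4-diol | OCC#CCO | starting material
12 | 4-[(tert-butyldimethylsilyl)oxy]but-2-yn-1-ol | OCC#CCO[Si](C)(C)C(C)(C)C | intermediate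
13 | sodium 2,2-bis(2-methoxyethoxy)-3-{[(tert-butyldimethylsilyl)oxy]methyl}-2,5-dihydro-1,2-oxaaluminol-2-uide (cyclic vinylalanate) | [Na+].CC(C)(C)[Si](C)(C)OCC1=CCO[Al-]1(OCCOC)OCCOC | intermediate
14 | (2Z)-4-[(tert-butyldimethylsilyl)oxy]-3-iodobut-2-en-1-ol | OC/C=C(/CO[Si](C)(C)C(C)(C)C)I | intermediate
15 | acrolein diethyl acetal, 3,3-diethoxyprop-1-ene | C=CC(OCC)OCC | starting material
16 | 9-(3,3-diethoxypropyl)-9-borabicyclo[3.3.1]nonane | CCOC(CCB1C2CCCC1CCC2)OCC | intermediate
17 | (2E)-3-{[(tert-butyldimethylsilyl)oxy]methyl}-6,6-diethoxyhex-2-en-1-ol | OC/C=C(/CO[Si](C)(C)C(C)(C)C)CCC(OCC)OCC | intermediate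
18 | (2E)-3-{[(tert-butyldimethylsilyl)oxy]methyl}-6,6-diethoxyhex-2-enal | O=C/C=C(/CO[Si](C)(C)C(C)(C)C)CCC(OCC)OCC | intermediate
19 | (4E,6S,7R,10E)-4-{[(tert-butyldimethylsilyl)oxy]methyl}-1,1-diethoxy-14-iodo-10-methyl-7-(prop-1-en-2-yl)pentadeca-4,10,14-trien-6-ol | C=C(I)CC/C=C(\C)CC[C@H](C(=C)C)[C@@H](O)/C=C(/CO[Si](C)(C)C(C)(C)C)CCC(OCC)OCC | intermediate
20 | (4E,6S,7R,10E)-1,1-diethoxy-4-(hydroxymethyl)-14-iodo-10-methyl-7-(prop-1-en-2-yl)pentadeca-4,10,14-trien-6-ol | C=C(I)CC/C=C(\C)CC[C@H](C(=C)C)[C@@H](O)/C=C(/CO)CCC(OCC)OCC | intermediate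
21 | (4E,6S,7R,10E)-4-(acetoxymethyl)-1,1-diethoxy-14-iodo-10-methyl-7-(prop-1-en-2-yl)pentadeca-4,10,14-trien-6-yl acetate | C=C(I)CC/C=C(\C)CC[C@H](C(=C)C)[C@@H](OC(C)=O)/C=C(/COC(C)=O)CCC(OCC)OCC | intermediate
22 | (4E,6S,7R,10E)-6-acetoxy-4-(acetoxymethyl)-14-iodo-10-methyl-7-(prop-1-en-2-yl)pentadeca-4,10,14-trienal | C=C(I)CC/C=C(\C)CC[C@H](C(=C)C)[C@@H](OC(C)=O)/C=C(/COC(C)=O)CCC=O | intermediate
23 | CNP0077636.1, (1R,2S,3E,7R,11E)-2,18-diacetoxycembra-3,8(19),11,15-tetraen-7-ol | C=C1CC/C=C(\C)CC[C@H](C(=C)C)[C@@H](OC(C)=O)/C=C(/COC(C)=O)CC[C@H]1O | target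

Total step count: 14. Longest linear sequence: 10 steps (steps 1–5, then 10–14).

Steps most likely to fail

Step 14 (macrocyclisation). What may go wrong is insufficient facial discrimination at the C7 aldehyde by the chiral chromium complex inside the folding chain, or loss of material to oligomerisation if the ligand slows the closure. The fallback sets the carbinol after the ring is closed. It sets out from 22, which is cyclised without chiral ligand (CrCl2 in excess, NiCl2 cat., DMSO/THF, high dilution). This should give the macrocycle as a mixture of 23 and its C7 epimer, the (7S)-alcohol F1. The mixture is oxidised with Dess–Martin periodinane/NaHCO3 to the C7 ketone conjugated with the C8=C19 methylene, the macrocyclic enone F2. F2 is then reduced 1,2 under Corey–Bakshi–Shibata control ((S)-2-methyl-CBS-oxazaborolidine, catecholborane, toluene, −78 °C). With the alkenyl carbon C8 as the larger group the usual model predicts 7R. The fallback comes back to the route at 23.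

Step 10 (asymmetric chromium allylation). What may go wrong is incomplete enantiofacial control, or slow turnover, when the trisubstituted allyl unit and the beta,beta-disubstituted enal meet on the chiral chromium catalyst; the anti relationship should stay secure. The fallback replaces catalyst control by resolution. It sets out from 10 and 18, which are coupled with ligand-free CrCl2 (THF, rt) to give the racemic anti adduct, that is 19 together with its enantiomer F3. Esterification with (S)-O-methylmandelic acid (DCC, DMAP) gives two diastereomeric esters, the (S)-O-methylmandelate of 19 F4 and the (S)-O-methylmandelate of the enantiomer F5, which are separated by chromatography. Methanolysis of F4 (K2CO3, MeOH) comes back to the route at 19.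

Step 4 (allylic oxidation). What may go wrong is poor site selectivity between the terminal and the internal trisubstituted alkene together with overoxidation, which would leave mixtures that are hard to separate. The fallback oxidises before the chain is extended, where an allylic acetate deactivates the inner alkene. It sets out from 2 (used as 3) and purchased geranyl acetate F6. SeO2/tBuOOH oxidation gives (2E,6E)-8-hydroxygeranyl acetate F7, and TBDPSCl/imidazole gives the silyl ether acetate F8. K2CO3/MeOH then frees the allylic alcohol F9, and CBr4/PPh3 gives the allylic bromide F10. Alkylation with 3 gives the silylalkyne F11, and K2CO3/MeOH gives the terminal alkyne F12. B-iodo-9-BBN gives the iodoalkenylborane F13, and AcOH then gives the iodoalkene silyl ether F14. TBAF removes the silyl group and comes back to the route at 9.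

Further compounds
F1 | step 14 | (1R,2S,3E,7S,11E)-2,18-diacetoxycembra-3,8(19),11,15-tetraen-7-ol (C7 epimer of 23) | C=C1CC/C=C(\C)CC[C@H](C(=C)C)[C@@H](OC(C)=O)/C=C(/COC(C)=O)CC[C@@H]1O
F2 | step 14 | (1R,2S,3E,11E)-2,18-diacetoxycembra-3,8(19),11,15-tetraen-7-one | C=C1CC/C=C(\C)CC[C@H](C(=C)C)[C@@H](OC(C)=O)/C=C(/COC(C)=O)CCC1=O
F3 | step 10 | (4E,6R,7S,10E)-4-{[(tert-butyldimethylsilyl)oxy]methyl}-1,1-diethoxy-14-iodo-10-methyl-7-(prop-1-en-2-yl)pentadeca-4,10,14-trien-6-ol (enantiomer of 19) | C=C(I)CC/C=C(\C)CC[C@@H](C(=C)C)[C@H](O)/C=C(/CO[Si](C)(C)C(C)(C)C)CCC(OCC)OCC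
F4 | step 10 | (2S)-2-methoxy-2-phenylacetate of 19 | C=C(I)CC/C=C(\C)CC[C@H](C(=C)C)[C@@H](OC(=O)[C@@H](OC)c1ccccc1)/C=C(/CO[Si](C)(C)C(C)(C)C)CCC(OCC)OCC
F5 | step 10 | (2S)-2-methoxy-2-phenylacetate of F3 | C=C(I)CC/C=C(\C)CC[C@@H](C(=C)C)[C@H](OC(=O)[C@@H](OC)c1ccccc1)/C=C(/CO[Si](C)(C)C(C)(C)C)CCC(OCC)OCC
F6 | step 4 | geranyl acetate | CC(=O)OC/C=C(\C)CCC=C(C)C
F7 | step 4 | (2E,6E)-8-hydroxy-3,7-dimethylocta-2,6-dien-1-yl acetate | CC(=O)OC/C=C(\C)CC/C=C(\C)CO
F8 | step 4 | (2E,6E)-8-[(tert-butyldiphenylsilyl)oxy]-3,7-dimethylocta-2,6-dien-1-yl acetate | CC(=O)OC/C=C(\C)CC/C=C(\C)CO[Si](c1ccccc1)(c1ccccc1)C(C)(C)C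
F9 | step 4 | (2E,6E)-8-[(tert-butyldiphenylsilyl)oxy]-3,7-dimethylocta-2,6-dien-1-ol | OC/C=C(\C)CC/C=C(\C)CO[Si](c1ccccc1)(c1ccccc1)C(C)(C)C
F10 | step 4 | [(2E,6E)-8-bromo-2,6-dimethylocta-2,6-dien-1-yl]oxy(tert-butyl)diphenylsilane | BrC/C=C(\C)CC/C=C(\C)CO[Si](c1ccccc1)(c1ccccc1)C(C)(C)C
F11 | step 4 | tert-butyl{[(2E,6E)-2,6-dimethyl-11-(trimethylsilyl)undeca-2,6-dien-10-yn-1-yl]oxy}diphenylsilane | C[Si](C)(C)C#CCC/C=C(\C)CC/C=C(\C)CO[Si](c1ccccc1)(c1ccccc1)C(C)(C)C
F12 | step 4 | tert-butyl{[(2E,6E)-2,6-dimethylundeca-2,6-dien-10-yn-1-yl]oxy}diphenylsilane | C#CCC/C=C(\C)CC/C=C(\C)CO[Si](c1ccccc1)(c1ccccc1)C(C)(C)C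
F13 | step 4 | 9-[(1Z,5E,9E)-11-[(tert-butyldiphenylsilyl)oxy]-2-iodo-6,10-dimethylundeca-1,5,9-trien-1-yl]-9-borabicyclo[3.3.1]nonane | I/C(CC/C=C(\C)CC/C=C(\C)CO[Si](c1ccccc1)(c1ccccc1)C(C)(C)C)=C\B1C2CCCC1CCC2
F14 | step 4 | tert-butyl{[(2E,6E)-10-iodo-2,6-dimethylundeca-2,6,10-trien-1-yl]oxy}diphenylsilane | C=C(I)CC/C=C(\C)CC/C=C(\C)CO[Si](c1ccccc1)(c1ccccc1)C(C)(C)C
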